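The rate constants on the list of suspects are unknown, but one ratio of them can be read from the plateaus of two runs, and the next charge can be judged by it.

all flasks: G 0.050 M; D 0.41 mM
- grey: J 0.067 M; L 0.055 M; run made earlier
- amber: J 0.15 M; L 0.055 M; run made earlier
- flask: J 0.100 M; L 0.0550 M; time 3.0 d

| run | time / d | X / % |
|---|---|---|
| grey | 0.625 | 79.7 |
| grey | 1.25 | 86.1 |
| grey | 2.00 | 87.8 |
| grey | 3.00 | 86.0 |
| grey | 4.00 | 86.8 |
| amber | 0.250 | 43.6 |
| amber | 0.500 | 64.2 |
| amber | 1.04 | 72.0 |
| amber | 2.08 | 73.8 |
| amber | 4.00 | 74.4 |

(readings scatter by 1 percentage point)

* why nothing more happens at 3.0 d, or that something still does (no working catalyst is left / L has run out first / all of G has reacted / it is still moving / forward and back rates have come level)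
* amount of X at 3.0 d, in percent of the G charged

- on the list of suspects stand: G + D <-> Q; L + Q -> D + X; J + D <-> E; L + E -> D + Z
- the reaction counts as stopped when no species that holds the G changes by six tenths of a point or more over the second half of the time

In each run D carries G through Q to X and J through E to Z, and each passage takes one L. The decision is whether the flask, with [J] at 0.100 M and [L] at 0.0550 M, can be left for 3.0 d or needs longer.

If both losses go in proportion to each substance's own concentration, the fall of [G] in powers of ten is a fixed multiple of the fall of [J]. That multiple is s, the selectivity factor. Take each plateau as the point where L is gone (L as limiting reagent), so that X and Z together equal the L charged. The last grey reading gives 10.7 and the last amber reading 10.8. Their mean is s = 10.7, so G reacts about ten times as readily as J.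

For the flask, my own trial takes Z at the mean of the two runs, 14.7 mM. That leaves J at 85.3%, a fall of 0.0691 of a power of ten, so G falls 0.739 and stands at 18.2%. This overspends L by 0.605 mM, and one correction along the slope gives 85.6% of J and X at 81.2%. The grey readings from 2.00 d on go 87.8%, 86.0% and 86.8%, down and up again with no steady drift, and the amber readings go from 73.8% at 2.08 d to 74.4% at 4.00 d. The time 3.0 d is longer than either of those first plateau readings, so the flask can be left for 3.0 d.

The forecast says L has run out first and 81.2%, on these grounds: “The two selectivities agree, which supports L exhaustion rather than catalyst death.”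

The flask gives L has run out first, with L at 0% and X at 80.9%.

    G + D ⇌ Q (K = 45.0 M⁻¹, k = 510 M⁻¹ h⁻¹)
    L + Q → D + X (k = 3400 M⁻¹ h⁻¹)
    J + D ⇌ E (K = 7.30 M⁻¹, k = 430 M⁻¹ h⁻¹)
    L + E → D + Z (k = 340 M⁻¹ h⁻¹)

L is down to 0.00799% by 1.50 d. At 30.0 d, ten times the time, X still stands at 80.9%, G at 19.0% and Z at 0.0146 M, so the flask has come to rest. Its end state, read the same way, gives s = 10.6. In the neighbour with [J] at 0.040 M, J ends at 79%, for which the carried s gives G at 8.50%, and that neighbour holds 6.2% at 3.00 d.

(The runs are calculated for an exercise, and the scatter is random.)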